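## Retrosynthetic overview

1. The C7=C8 bond is cut by a Julia–Kocienski olefination into the C10 ring sulfone 20 and the aryl C30 polyenal 27. Aldehyde 27 comes from crocetindialdehyde 24 and the benzylic Wittig salt 23 (C10 + C20 + C10).
2. The cyclohexadiene ring is not closed directly: SO2 is placed between C3 and C4 to give the seven-membered thiepane 1,1-dioxide 14, and a Ramberg–Bäcklund reaction contracts it (7 → 6) while creating C3=C4.
3. Enabling feature: in the six-membered ring the cis C3=C4 bond (both carbons CH) sits next to the exocyclic C5=CH2. A sulfur bridging C3 and C4 is therefore flanked by an allylically activated α-carbon (C4) and a plain CH2 (C3); excising it leaves exactly the ring 1,3-diene, and C6 is not involved.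
4. Thiepane 13 arises by 7-endo thiol–ene closure of an acyclic 1,5-diene whose isopropenyl CH3 (the future C4) has been chlorinated and thiolated. The whole C10 skeleton and C6 come from an enantioselective Ireland–Claisen rearrangement of prenyl 3-methylbut-3-enoate 4.
5. Ring order: aryl ring bought; thiepane ring (step 7); six-membered carbocycle by contraction (step 9).

Key step: step 9

Remark 1: carotenoid numbering is used. Ring: C1 (CMe2), C2 (CH2), C3=C4, C5 (bearing the exocyclic CH2, C18), C6 (stereocentre, S in the target); chain C7–C15 and C15′–C7′; then the aryl ring.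
Remark 2: the sense of induction in step 2 is assumed as drawn for the (4S,5S)-boron controller; if the (2S)-acid predominated, the enantiomeric controller would be used with no other change.
Remark 3: crocetindialdehyde 24 and 2,3,4-trimethylbenzaldehyde 21 are taken as purchasable building blocks.

## Route

Step 1
Reactants: 1 3-methylbut-3-enoic acid; 2 1-bromo-3-methylbut-2-ene (prenyl bromide)
Product: 4 3-methylbut-2-en-1-yl 3-methylbut-3-enoate, via potassium carboxylate 3 (not isolated)
Conditions: KHCO3, DMF, 0 °C → rt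
Reagents that add atoms: none
Why: Carboxylate O-alkylation (SN2 on the primary allylic bromide) under bicarbonate, mild enough that the β,γ-double bond should not move into conjugation.

Step 2
Reactants: 4 3-methylbut-2-en-1-yl 3-methylbut-3-enoate
Product: 7 (2R)-3,3-dimethyl-2-(prop-1-en-2-yl)pent-4-enoic acid, via boron ketene acetal 5 (not isolated), via boron carboxylate 6 (not isolated)
Conditions: (4S,5S)-2-bromo-4,5-diphenyl-1,3-bis(4-methylbenzenesulfonyl)-1,3,2-diazaborolidine (1.2 equiv, prepared from the (1S,2S)-bis-sulfonamide and BBr3), Et3N, toluene/hexane, −78 °C → −20 °C → 4 °C; aqueous work-up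
Reagents that add atoms: none
Why: Enantioselective ester-enolate (Ireland–Claisen) rearrangement: soft enolisation gives a chiral boron ketene acetal that rearranges through a chair [3,3] transition state, the C2-symmetric bis-sulfonamide ligand shielding one enolate face so that C6 is set at the α-carbon, while the prenyl terminus becomes the non-stereogenic CMe2 (C1).

Step 3
Reactants: 7 (2R)-3,3-dimethyl-2-(prop-1-en-2-yl)pent-4-enoic acid
Product: 8 (2R)-3,3-dimethyl-2-(prop-1-en-2-yl)pent-4-en-1-ol
Conditions: LiAlH4, Et2O, 0 °C → rt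
Reagents that add atoms: none
Why: Hydride reduction of the carboxylic acid; C6 is protected from enolisation as the carboxylate, and the low temperature keeps the 3,3-dimethyl-1,5-diene from Cope rearrangement.

Step 4
Reactants: 8 (2R)-3,3-dimethyl-2-(prop-1-en-2-yl)pent-4-en-1-ol
Product: 9 tert-butyl{[(2R)-3,3-dimethyl-2-(prop-1-en-2-yl)pent-4-en-1-yl]oxy}diphenylsilane
Conditions: tert-butyl(chloro)diphenylsilane, imidazole, 4-(dimethylamino)pyridine (cat.), DMF, rt
Reagents that add atoms: tert-butyl(chloro)diphenylsilane, CC(C)(C)[Si](Cl)(c1ccccc1)c1ccccc1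
Why: Standard silylation of the primary alcohol; the silyl ether prevents chloroetherification in step 5 and should survive the base of step 9.

Step 5
Reactants: 9 tert-butyl{[(2R)-3,3-dimethyl-2-(prop-1-en-2-yl)pent-4-en-1-yl]oxy}diphenylsilane
Product: 10 tert-butyl{[(2S)-2-(3-chloroprop-1-en-2-yl)-3,3-dimethylpent-4-en-1-yl]oxy}diphenylsilane
Conditions: Ca(OCl)2, solid CO2, CH2Cl2/H2O, 0 °C
Reagents that add atoms: calcium hypochlorite, [Ca+2].[O-]Cl.[O-]Cl
Why: Ene-type allylic chlorination by HOCl: the electron-richer 1,1-disubstituted isopropenyl alkene should react before the monosubstituted vinyl group, chlorine adds to the terminal CH2 and the proton is lost from the methyl group rather than from the hindered C6–H, so the stereocentre is untouched (the descriptor changes only through the priority rules).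

Step 6
Reactants: 10 tert-butyl{[(2S)-2-(3-chloroprop-1-en-2-yl)-3,3-dimethylpent-4-en-1-yl]oxy}diphenylsilane
Product: 11 S-[(3S)-3-({[tert-butyl(diphenyl)silyl]oxy}methyl)-4,4-dimethyl-2-methylidenehex-5-en-1-yl] ethanethioate
Conditions: KSC(O)CH3, DMF, 0 °C → rt
Reagents that add atoms: potassium thioacetate, CC(=O)[S-].[K+]
Why: SN2 displacement of the primary allylic chloride by thioacetate (an SN2′ path would give the same compound, because the two CH2 termini of the 2-substituted allyl unit are equivalent).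

Step 7
Reactants: 11 S-[(3S)-3-({[tert-butyl(diphenyl)silyl]oxy}methyl)-4,4-dimethyl-2-methylidenehex-5-en-1-yl] ethanethioate
Product: 13 tert-butyl{[(4S)-5,5-dimethyl-3-methylidenethiepan-4-yl]methoxy}diphenylsilane, via allylic thiol 12 (not isolated)
Conditions: NH3 (7 M in CH3OH), degassed, 0 °C; evaporate; then 2,2-dimethoxy-2-phenylacetophenone (cat.), hν (365 nm), degassed EtOAc, high dilution (about 0.005 M), rt
Reagents that add atoms: none
Why: Aminolysis frees the thiol, and an intramolecular radical thiol–ene reaction closes the thiepane: the thiyl radical attacks the terminal vinyl carbon C3 (anti-Markovnikov, 7-endo-trig; the internal carbon is neopentylic), S–H transfer carries the chain, and high dilution at room temperature should suppress oligomerisation and Cope rearrangement.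

Step 8
Reactants: 13 tert-butyl{[(4S)-5,5-dimethyl-3-methylidenethiepan-4-yl]methoxy}diphenylsilane
Product: 14 (4S)-4-({[tert-butyl(diphenyl)silyl]oxy}methyl)-5,5-dimethyl-3-methylidenethiepane 1,1-dioxide
Conditions: (NH4)6Mo7O24·4H2O (cat.), 30% H2O2, EtOH, 0 °C → rt
Reagents that add atoms: hydrogen peroxide, OO
Why: Molybdate-catalysed peroxide oxidation of the sulfide to the sulfone, which should be much faster than epoxidation of the 1,1-disubstituted alkene (electron-poor once it is part of an allylic sulfone).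

Step 9
Reactants: 14 (4S)-4-({[tert-butyl(diphenyl)silyl]oxy}methyl)-5,5-dimethyl-3-methylidenethiepane 1,1-dioxide
Product: 17 tert-butyl{[(1S)-6,6-dimethyl-2-methylidenecyclohex-3-en-1-yl]methoxy}diphenylsilane, via α-bromo sulfone 15 (not isolated), via thiirane dioxide 16 (not isolated)
Conditions: KOH/Al2O3, CBr2F2, (CH3)3COH/CH2Cl2, 0 °C → rt
Reagents that add atoms: none
Why: Ramberg–Bäcklund reaction in its one-pot halogenative form: KOH deprotonates the sulfone at C4, which is both α to sulfur and allylic to the exocyclic C5=CH2, and CBr2F2 transfers bromine to this carbanion to give 15. A second deprotonation at C3 is followed by intramolecular displacement of bromide (1,3-elimination, 3-exo-tet) to the thiirane 1,1-dioxide 16, which loses SO2 cheletropically. The six-membered carbocycle is thus closed by forming the C3–C4 bond inside the seven-membered ring, which contracts by the sulfur atom; the closest precedents are Ramberg–Bäcklund contractions of thiepane 1,1-dioxides to cyclohexenes and of allylic sulfones to 1,3-dienes. No stereocentre is created: C3=C4 can only be cis in the six-membered ring, and C6 should keep its configuration because its hydrogen is merely allylic and far less acidic than the α-sulfonyl hydrogens. The step needs the new double bond exactly between the two carbons that carried sulfur, which the sulfone dictates, and it needs the exocyclic double bond not to migrate, which fast bromination of the allylic sulfonyl anion at 0 °C on a heterogeneous base should secure.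

Step 10
Reactants: 17 tert-butyl{[(1S)-6,6-dimethyl-2-methylidenecyclohex-3-en-1-yl]methoxy}diphenylsilane
Product: 18 [(1S)-6,6-dimethyl-2-methylidenecyclohex-3-en-1-yl]methanol
Conditions: Bu4NF, THF, 0 °C → rt
Reagents that add atoms: none
Why: Fluoride-mediated desilylation under nearly neutral conditions that should leave the diene and C6 untouched.

Step 11
Reactants: 18 [(1S)-6,6-dimethyl-2-methylidenecyclohex-3-en-1-yl]methanol
Product: 19 5-({[(1S)-6,6-dimethyl-2-methylidenecyclohex-3-en-1-yl]methyl}sulfanyl)-1-phenyl-1H-tetrazole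
Conditions: 1-phenyl-1H-tetrazole-5-thiol, PPh3, diisopropyl azodicarboxylate, THF, 0 °C → rt
Reagents that add atoms: 1-phenyl-1H-tetrazole-5-thiol, Sc1nnnn1-c1ccccc1
Why: Mitsunobu thioetherification: the primary alcohol is activated as its oxyphosphonium ion and displaced at C7 by the acidic thiol, under neutral conditions that do not touch C6 or the diene.

Step 12
Reactants: 19 5-({[(1S)-6,6-dimethyl-2-methylidenecyclohex-3-en-1-yl]methyl}sulfanyl)-1-phenyl-1H-tetrazole
Product: 20 5-({[(1S)-6,6-dimethyl-2-methylidenecyclohex-3-en-1-yl]methyl}sulfonyl)-1-phenyl-1H-tetrazole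
Conditions: (NH4)6Mo7O24·4H2O (cat.), 30% H2O2, EtOH, 0 °C → rt
Reagents that add atoms: hydrogen peroxide, OO
Why: Chemoselective molybdate/peroxide oxidation of the sulfide to the sulfone; without a directing hydroxyl group the diene should be epoxidised far more slowly than sulfur is oxidised.

Step 13
Reactants: 21 2,3,4-trimethylbenzaldehyde
Product: 22 (2,3,4-trimethylphenyl)methanol
Conditions: NaBH4, CH3OH, 0 °C
Reagents that add atoms: none
Why: Borohydride reduction of the aryl aldehyde.

Step 14
Reactants: 22 (2,3,4-trimethylphenyl)methanol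
Product: 23 triphenyl[(2,3,4-trimethylphenyl)methyl]phosphonium bromide
Conditions: Ph3P·HBr, CH3CN, reflux
Reagents that add atoms: triphenylphosphine hydrobromide, [Br-].c1ccc(cc1)[PH+](c1ccccc1)c1ccccc1
Why: Acid-promoted substitution of the electron-rich benzylic alcohol by triphenylphosphine through the stabilised benzylic cation.

Step 15
Reactants: 23 triphenyl[(2,3,4-trimethylphenyl)methyl]phosphonium bromide; 24 crocetindialdehyde, (2E,4E,6E,8E,10E,12E,14E)-2,6,11,15-tetramethylhexadeca-2,4,6,8,10,12,14-heptaenedial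
Product: 27 (2E,4E,6E,8E,10E,12E,14E,16E)-2,6,11,15-tetramethyl-17-(2,3,4-trimethylphenyl)heptadeca-2,4,6,8,10,12,14,16-octaenal, via phosphonium ylide 25 (not isolated), via 16Z aldehyde 26 (not isolated)
Conditions: NaOCH3, CH3OH/CH2Cl2, 0 °C → rt, 24 in excess (3 equiv, recovered); then I2 (cat.), toluene, daylight, rt; dark work-up
Reagents that add atoms: none
Why: Wittig reaction of the semi-stabilised benzylic ylide with one aldehyde of the symmetrical dialdehyde (excess dialdehyde should favour mono-olefination), followed by iodine-catalysed equilibration of the new C7′=C8′ bond to the E isomer at a stage that carries no stereocentre.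

Step 16
Reactants: 20 5-({[(1S)-6,6-dimethyl-2-methylidenecyclohex-3-en-1-yl]methyl}sulfonyl)-1-phenyl-1H-tetrazole; 27 (2E,4E,6E,8E,10E,12E,14E,16E)-2,6,11,15-tetramethyl-17-(2,3,4-trimethylphenyl)heptadeca-2,4,6,8,10,12,14,16-octaenal
Product: 30 target, 1,2,3-trimethyl-4-[(1E,3E,5E,7E,9E,11E,13E,15E,17E)-18-[(1S)-6,6-dimethyl-2-methylidenecyclohex-3-en-1-yl]-3,7,12,16-tetramethyloctadeca-1,3,5,7,9,11,13,15,17-nonaen-1-yl]benzene, via sulfonyl carbanion 28 (not isolated), via alkoxide adduct 29 (not isolated)
Conditions: KN(SiMe3)2 (0.95 equiv relative to 20), THF, −78 °C; then 27 in THF, −78 °C → rt, argon, dark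
Reagents that add atoms: none
Why: Julia–Kocienski olefination: the C7 carbanion adds to the enal, and Smiles rearrangement followed by anti-elimination of SO2 and the tetrazolyl oxide should give the (E)-C7=C8 bond (potassium counter-ion, open transition state); C6–H is not acidic in the sulfone, and keeping the base below one equivalent at −78 °C limits exposure of the triply allylic C6–H of the product.

## Compound list

1 | 3-methylbut-3-enoic acid | C=C(C)CC(=O)O | starting material
2 | 1-bromo-3-methylbut-2-ene (prenyl bromide) | CC(C)=CCBr | starting material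
3 | potassium 3-methylbut-3-enoate | C=C(C)CC(=O)[O-].[K+] | intermediate
4 | 3-methylbut-2-en-1-yl 3-methylbut-3-enoate | C=C(C)CC(=O)OCC=C(C)C | intermediate
5 | (4S,5S)-2-{[3-methyl-1-(3-methylbut-2-en-1-yloxy)buta-1,3-dien-1-yl]oxy}-4,5-diphenyl-1,3-bis(4-methylbenzenesulfonyl)-1,3,2-diazaborolidine (boron ketene acetal of 4) | C=C(C)C=C(OCC=C(C)C)OB1N(S(=O)(=O)c2ccc(C)cc2)[C@@H](c2ccccc2)[C@H](c2ccccc2)N1S(=O)(=O)c1ccc(C)cc1 | intermediate
6 | (4S,5S)-4,5-diphenyl-1,3-bis(4-methylbenzenesulfonyl)-1,3,2-diazaborolidin-2-yl (2R)-3,3-dimethyl-2-(prop-1-en-2-yl)pent-4-enoate | C=CC(C)(C)[C@@H](C(C)=C)C(=O)OB1N(S(=O)(=O)c2ccc(C)cc2)[C@@H](c2ccccc2)[C@H](c2ccccc2)N1S(=O)(=O)c1ccc(C)cc1 | intermediate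
7 | (2R)-3,3-dimethyl-2-(prop-1-en-2-yl)pent-4-enoic acid | C=CC(C)(C)[C@@H](C(C)=C)C(=O)O | intermediate
8 | (2R)-3,3-dimethyl-2-(prop-1-en-2-yl)pent-4-en-1-ol | C=CC(C)(C)[C@@H](C(C)=C)CO | intermediate
9 | tert-butyl{[(2R)-3,3-dimethyl-2-(prop-1-en-2-yl)pent-4-en-1-yl]oxy}diphenylsilane | C=CC(C)(C)[C@@H](C(C)=C)CO[Si](c1ccccc1)(c1ccccc1)C(C)(C)C | intermediate
10 | tert-butyl{[(2S)-2-(3-chloroprop-1-en-2-yl)-3,3-dimethylpent-4-en-1-yl]oxy}diphenylsilane | C=CC(C)(C)[C@@H](C(=C)CCl)CO[Si](c1ccccc1)(c1ccccc1)C(C)(C)C | intermediate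
11 | S-[(3S)-3-({[tert-butyl(diphenyl)silyl]oxy}methyl)-4,4-dimethyl-2-methylidenehex-5-en-1-yl] ethanethioate | C=CC(C)(C)[C@@H](C(=C)CSC(C)=O)CO[Si](c1ccccc1)(c1ccccc1)C(C)(C)C | intermediate
12 | (3S)-3-({[tert-butyl(diphenyl)silyl]oxy}methyl)-4,4-dimethyl-2-methylidenehex-5-ene-1-thiol | C=CC(C)(C)[C@@H](C(=C)CS)CO[Si](c1ccccc1)(c1ccccc1)C(C)(C)C | intermediate
13 | tert-butyl{[(4S)-5,5-dimethyl-3-methylidenethiepan-4-yl]methoxy}diphenylsilane | C=C1CSCCC(C)(C)[C@@H]1CO[Si](c1ccccc1)(c1ccccc1)C(C)(C)C | intermediate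
14 | (4S)-4-({[tert-butyl(diphenyl)silyl]oxy}methyl)-5,5-dimethyl-3-methylidenethiepane 1,1-dioxide | C=C1CS(=O)(=O)CCC(C)(C)[C@@H]1CO[Si](c1ccccc1)(c1ccccc1)C(C)(C)C | intermediate
15 | (4S)-2-bromo-4-({[tert-butyl(diphenyl)silyl]oxy}methyl)-5,5-dimethyl-3-methylidenethiepane 1,1-dioxide (C2 epimers) | C=C1C(Br)S(=O)(=O)CCC(C)(C)[C@@H]1CO[Si](c1ccccc1)(c1ccccc1)C(C)(C)C | intermediate
16 | (3S)-3-({[tert-butyl(diphenyl)silyl]oxy}methyl)-4,4-dimethyl-2-methylidene-7-thiabicyclo[4.1.0]heptane 7,7-dioxide | C=C1C2C(CC(C)(C)[C@@H]1CO[Si](c1ccccc1)(c1ccccc1)C(C)(C)C)S2(=O)=O | intermediate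
17 | tert-butyl{[(1S)-6,6-dimethyl-2-methylidenecyclohex-3-en-1-yl]methoxy}diphenylsilane | C=C1C=CCC(C)(C)[C@@H]1CO[Si](c1ccccc1)(c1ccccc1)C(C)(C)C | intermediate
18 | [(1S)-6,6-dimethyl-2-methylidenecyclohex-3-en-1-yl]methanol | C=C1C=CCC(C)(C)[C@@H]1CO | intermediate
19 | 5-({[(1S)-6,6-dimethyl-2-methylidenecyclohex-3-en-1-yl]methyl}sulfanyl)-1-phenyl-1H-tetrazole | C=C1C=CCC(C)(C)[C@@H]1CSc1nnnn1-c1ccccc1 | intermediate
20 | 5-({[(1S)-6,6-dimethyl-2-methylidenecyclohex-3-en-1-yl]methyl}sulfonyl)-1-phenyl-1H-tetrazole | C=C1C=CCC(C)(C)[C@@H]1CS(=O)(=O)c1nnnn1-c1ccccc1 | intermediate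
21 | 2,3,4-trimethylbenzaldehyde | Cc1ccc(C=O)c(C)c1C | starting material
22 | (2,3,4-trimethylphenyl)methanol | Cc1ccc(CO)c(C)c1C | intermediate
23 | triphenyl[(2,3,4-trimethylphenyl)methyl]phosphonium bromide | Cc1ccc(C[P+](c2ccccc2)(c2ccccc2)c2ccccc2)c(C)c1C.[Br-] | intermediate
24 | crocetindialdehyde, (2E,4E,6E,8E,10E,12E,14E)-2,6,11,15-tetramethylhexadeca-2,4,6,8,10,12,14-heptaenedial | O=C/C(C)=C/C=C/C(C)=C/C=C/C=C(C)/C=C/C=C(C)/C=O | starting material
25 | triphenyl[(2,3,4-trimethylphenyl)methylidene]-λ5-phosphane (ylide) | Cc1ccc(C=P(c2ccccc2)(c2ccccc2)c2ccccc2)c(C)c1C | intermediate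
26 | (2E,4E,6E,8E,10E,12E,14E,16Z)-2,6,11,15-tetramethyl-17-(2,3,4-trimethylphenyl)heptadeca-2,4,6,8,10,12,14,16-octaenal | O=C/C(C)=C/C=C/C(C)=C/C=C/C=C(C)/C=C/C=C(C)/C=C\c1ccc(C)c(C)c1C | intermediate
27 | (2E,4E,6E,8E,10E,12E,14E,16E)-2,6,11,15-tetramethyl-17-(2,3,4-trimethylphenyl)heptadeca-2,4,6,8,10,12,14,16-octaenal | O=C/C(C)=C/C=C/C(C)=C/C=C/C=C(C)/C=C/C=C(C)/C=C/c1ccc(C)c(C)c1C | intermediate
28 | potassium [(1S)-6,6-dimethyl-2-methylidenecyclohex-3-en-1-yl][(1-phenyl-1H-tetrazol-5-yl)sulfonyl]methanide | C=C1C=CCC(C)(C)[C@@H]1[CH-]S(=O)(=O)c1nnnn1-c1ccccc1.[K+] | intermediate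
29 | potassium alkoxide of the β-hydroxy sulfone from 28 and 27 (1-[(1S)-6,6-dimethyl-2-methylidenecyclohex-3-en-1-yl]-3,7,12,16-tetramethyl-1-[(1-phenyl-1H-tetrazol-5-yl)sulfonyl]-18-(2,3,4-trimethylphenyl)octadeca-3,5,7,9,11,13,15,17-octaen-2-olate, all-E, C7/C8 diastereomers) | C=C1C=CCC(C)(C)[C@@H]1C(S(=O)(=O)c1nnnn1-c1ccccc1)C([O-])/C(C)=C/C=C/C(C)=C/C=C/C=C(C)/C=C/C=C(C)/C=C/c1ccc(C)c(C)c1C.[K+] | intermediate
30 | 1,2,3-trimethyl-4-[(1E,3E,5E,7E,9E,11E,13E,15E,17E)-18-[(1S)-6,6-dimethyl-2-methylidenecyclohex-3-en-1-yl]-3,7,12,16-tetramethyloctadeca-1,3,5,7,9,11,13,15,17-nonaen-1-yl]benzene | C=C1C=CCC(C)(C)[C@@H]1/C=C/C(C)=C/C=C/C(C)=C/C=C/C=C(C)/C=C/C=C(C)/C=C/c1ccc(C)c(C)c1C | target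

## Step count and risks

Total steps: 16. Longest linear sequence: 13 steps (steps 1–12, then step 16); the aryl branch (steps 13–15) joins in step 16.

Steps most likely to fail:

Step 2. The chiral boron reagent may enolise the β,γ-unsaturated ester to a mixture of enolate geometries, so that facial discrimination at C6 is incomplete and the acid is formed with insufficient enantiomeric purity. The fallback sets out from 4 and comes back at 7 and replaces reagent control by resolution. Compound 4 is rearranged without stereocontrol (LiN(iPr)2, Me3SiCl, THF, −78 °C → rt, then dilute HCl) to racemic 3,3-dimethyl-2-(prop-1-en-2-yl)pent-4-enoic acid F1. The acid is resolved by fractional crystallisation of its salt with 1-phenylethylamine, 1-phenylethylammonium (2R)-3,3-dimethyl-2-(prop-1-en-2-yl)pent-4-enoate F2 (the amine is taken as the enantiomer that makes the salt of the (2R)-acid the less soluble one). Acidification of F2 with dilute HCl releases 7.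

Step 7. The thiyl radical may add intermolecularly, or the product, itself a cyclic allylic sulfide, may be reopened by radical addition–fragmentation, so that oligomers grow at the expense of the thiepane. The fallback sets out from 10 and comes back at 13 and closes the ring by ionic displacement. The vinyl group of 10 is hydroborated selectively (9-borabicyclo[3.3.1]nonane, THF, then NaBO3·4H2O) to (4S)-4-({[tert-butyl(diphenyl)silyl]oxy}methyl)-5-(chloromethyl)-3,3-dimethylhex-5-en-1-ol F3. The alcohol is converted (CH3SO2Cl, Et3N, CH2Cl2, 0 °C) into (4S)-4-({[tert-butyl(diphenyl)silyl]oxy}methyl)-5-(chloromethyl)-3,3-dimethylhex-5-en-1-yl methanesulfonate F4. Slow addition of F4 to Na2S·9H2O in DMF at high dilution displaces chloride and mesylate in turn and gives 13.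

Step 9. Under hydroxide the allylic sulfonyl anion may be reprotonated at the exocyclic carbon (migration of the C5=CH2 bond into the ring) or be brominated twice before the 1,3-elimination, and prolonged contact of the diene with base may move its double bonds. The fallback sets out from 14 and comes back at 17 and separates halogenation from contraction. Sulfone 14 is lithiated once at C4 (LiN(SiMe3)2, THF, −78 °C) and chlorinated with C2Cl6 to the isolated α-chloro sulfone (4S)-4-({[tert-butyl(diphenyl)silyl]oxy}methyl)-2-chloro-5,5-dimethyl-3-methylidenethiepane 1,1-dioxide F5. Treatment of F5 with KOC(CH3)3 in THF at −78 °C → 0 °C then effects the 1,3-elimination and loss of SO2 to give 17, without hydroxide or a halogen-transfer reagent in contact with the diene.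

## Further compounds

F1 | step 2 | racemic 3,3-dimethyl-2-(prop-1-en-2-yl)pent-4-enoic acid | C=CC(C)(C)C(C(C)=C)C(=O)O
F2 | step 2 | 1-phenylethylammonium (2R)-3,3-dimethyl-2-(prop-1-en-2-yl)pent-4-enoate (the amine, a single enantiomer, is drawn without its configuration) | C=CC(C)(C)[C@@H](C(C)=C)C(=O)[O-].CC([NH3+])c1ccccc1
F3 | step 7 | (4S)-4-({[tert-butyl(diphenyl)silyl]oxy}methyl)-5-(chloromethyl)-3,3-dimethylhex-5-en-1-ol | OCCC(C)(C)[C@@H](C(=C)CCl)CO[Si](c1ccccc1)(c1ccccc1)C(C)(C)C
F4 | step 7 | (4S)-4-({[tert-butyl(diphenyl)silyl]oxy}methyl)-5-(chloromethyl)-3,3-dimethylhex-5-en-1-yl methanesulfonate | CS(=O)(=O)OCCC(C)(C)[C@@H](C(=C)CCl)CO[Si](c1ccccc1)(c1ccccc1)C(C)(C)C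
F5 | step 9 | (4S)-4-({[tert-butyl(diphenyl)silyl]oxy}methyl)-2-chloro-5,5-dimethyl-3-methylidenethiepane 1,1-dioxide (C2 epimers) | C=C1C(Cl)S(=O)(=O)CCC(C)(C)[C@@H]1CO[Si](c1ccccc1)(c1ccccc1)C(C)(C)C
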